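(The readings are calculated for substances that don't exist; noise was put on by code.)

**Count first.** Count the coupling partner. You asked for a quick number for ash, and your hunch was that its coupling partner charge is the cap. Ash holds 0.600 M of coupling partner, less than its 1.40 M of starting material, so coupling partner is the limiting reagent there, and your ceiling is 42.9 % of the starting material charged. Don't expect to reach it.

| flask | starting material | coupling partner | target | time |
|---|---|---|---|---|
| elm | 0.400 M | 0.600 M |  |  |
| maple | 0.400 M | 0.600 M | 0.120 M |  |
| oak | 0.400 M | 0.300 M |  |  |
| cedar | 0.800 M | 0.600 M |  |  |
| ash | 1.40 M | 0.600 M |  | 3.9 min |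

- elm run (time / min: [target] / M): 0.65: 0.059; 1.3: 0.103; 1.9: 0.122; 2.6: 0.136; 3.2: 0.145; 3.9: 0.155
- maple run (time / min: [target] / M): 0.65: 0.175; 1.3: 0.195; 1.9: 0.219; 2.6: 0.232; 3.2: 0.228; 3.9: 0.231
- oak run (time / min: [target] / M): 0.65: 0.045; 1.3: 0.074; 1.9: 0.093; 2.6: 0.097; 3.2: 0.106; 3.9: 0.109
- cedar run (time / min: [target] / M): 0.65: 0.117; 1.3: 0.170; 1.9: 0.203; 2.6: 0.216; 3.2: 0.233; 3.9: 0.233

(readings scatter by 0.004 M)

- Overall: starting material + coupling partner -> target.
- Constant volume, constant temperature.
- Bound and free are read together.
- An order is taken over about fifteen percent of the charge, up and down.

* how the opening rate goes with [starting material] round the charge of the elm run: the exponent of the rate at two percent of starting material gone to target (one fixed amount of target, the same in the runs compared)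
* how the opening rate goes with [coupling partner] round the charge of the elm run: the exponent of the rate at two percent of starting material gone to target
* target in the ash run at 3.9 min, as a share of the starting material charged

**The ratio.** Each target made takes one coupling partner out of the charge. So subtract [target] from the charge, whatever form the remainder sits in, and divide [target] by that remainder. In cedar at 3.9 min, 0.233 M stands over 0.367 M, which gives 0.635, the hold ratio: target over coupling partner outside target, at one fixed time. Elm has the same coupling partner charge and reads 0.348. Cedar has twice the starting material of elm, so with coupling partner held at 0.600 M, take the ratio as growing with the starting material charged to the power 0.866.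

**My number.** Carry that power to ash, which has the same coupling partner charge. Its hold ratio comes to 1.03. Turn it back: target is the charge times the ratio over one plus the ratio, so 0.305 M, or 21.8 % of the starting material. Two readings carry this, so hold it loosely.

The forecast gives orders of 1 in starting material and 0.35 in coupling partner, and 23 % for ash, higher than my figure, holding that “ash should plateau near 0.32–0.34 M by 3.9 min”.

**The flask.** Ash gives 21.0 %, and round the charge of elm the orders are 1.0 in starting material and 0.59 in coupling partner, from these steps:

    starting material + coupling partner ⇌ target (2.448 M⁻¹ min⁻¹, 0.1812 min⁻¹)
    2 coupling partner ⇌ idle reagent dimer, settled at all times (12.80 M⁻¹)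
    2 starting material → homo dimer (0.3960 M⁻¹ min⁻¹)

Fitted with the main steps alone, the readings leave a residual of 3.9 in units of the scatter. Ash's hold ratio now reads 0.965, a little below my 1.03, its remainder being free coupling partner and that held in idle reagent dimer. Try elm's ratio on oak, charged 0.300 M of coupling partner: it gives 0.0774 M, and oak read 0.109 M at 3.9 min.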